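Its constants are those of an exercise; the result is computed.

A closed, stirred, isothermal vessel runs a ping-pong enzyme cycle whose first product is caught by further starting material.

    starting material + free enzyme ⇌ first complex (K1 = 220 /M, k1 = 4.7 × 10⁶ /M/s)
    first complex → loaded enzyme + first product (k2 = 2000 /s)
    second substrate + loaded enzyme ⇌ second complex (K3 = 95 /M, k3 = 1.7 × 10⁷ /M/s)
    second complex → free enzyme + target (k4 = 810 /s)
    starting material + first product ⇌ idle adduct, settled at all times (K5 = 17000 /M)

| setting | south-east | south-west |
|---|---|---|
| starting material | 5.0 mM | 5.0 mM |
| second substrate | 4.80 mM | 9.50 mM |
| free enzyme | 0.50 µM | 0.50 µM |
| time | 8.0 s | 8.0 s |

* part of the starting material that has reacted at the end, south-east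
* part of the starting material that has reacted at the end, south-west
* what raising the concentration of second substrate from its lowest to its highest value here does to the part of the starting material that has reacted (changes below 5 percentage points count as none) (it rises / no change / it falls)

- amounts and yields of first product count idle adduct too
- what has gone from starting material into another species counts as reacted, even if it can come back
- run time (south-east): 8.0 s

Free enzyme is far scarcer than starting material, so the enzyme forms run at steady state, and this estimate freezes [starting material] and [second substrate] at their charges. A complex can fall back as well as go on, so a binding does not always lead to a turn. Loaded enzyme therefore waits 2.72 ms per turn in south-east and 1.37 ms in south-west, and the wait of free enzyme plus the two chemical steps adds 2.23 ms. A turn thus takes 4.95 ms in south-east and 3.61 ms in south-west. This cycle time is the sum of the stage times for one enzyme molecule at frozen concentrations, and it is far shorter than the run.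

K5[starting material] starts at 85, so at the start nearly all first product goes to idle adduct, and this estimate counts two starting material per turn. The part reacted is then two times enzyme times time, over cycle time times charge: 32.3% in south-east and 44.4% in south-west, so with more second substrate it rises.

The forecast gave 30% and 41.3%, both lower than these frozen figures , and it rises, with “about two starting material molecules are consumed per turnover”.

The simulation gives 30.0% in south-east and 41.4% in south-west, so it rises, by 11 percentage points.

The frozen figure for south-west stands 3 points above the simulation, and at the end of that flask [starting material] is 59% of its charge, less than [second substrate] at 89%. The neighbour flask, south-west with 2.0 × 10⁻⁴ mM of free enzyme, has the same cycle time, which gives 17.7%, and its simulated part reacted is 17.2%.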